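## Retrosynthetic overview

- **Numbering:** C1 is the butenolide α-carbon, C2–C4 are (CH2)3, C5 is CH(CH2OAc), C6–C8 are (CH2)3, C9 is CH(CH2OAc), C10–C11 are (CH2)2, then C12=C13(CH3), and C14 is CH2OH.
- **Feature:** C5 and C9 are both R, both carry CH2OAc and are bridged by C6–C8. C5–C9 plus the two acetoxymethyl carbons is therefore a masked C2-symmetric (2R,6R)-2,6-disubstituted heptanedioic acid. Only the arm ends (butenolide ring versus Z-allylic alcohol) break the symmetry.
- **Late disconnections:** the acetates go back to TBS ethers, with C14–OH held as a TBDPS ether. C1–C2 comes from a ruthenium-catalysed alkene–alkyne coupling and C12=C13 from a Still–Gennari olefination. Both arms then collapse to the homotopic allyl groups of one C2-symmetric diene.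
- **Key disconnection:** C4–C5 and C9–C10 are cut together, by a twofold Ireland–Claisen rearrangement of the pimelate of (S)-but-3-en-2-ol. The resulting (E)-crotyl arms are trimmed to allyl by ethenolysis.
- **Ring order:** the butenolide is the only ring. It is closed late (step 11) by lactonisation after the C1–C2 coupling, and the key step closes no ring.

Key step: step 2

Assumption: alcohol 2 is bought in high enantiomeric purity. Both stereocentres come from it by chirality transfer, so its purity limits each rearrangement event.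

## Route

Step 1
Reactants: 1 heptanedioic acid (pimelic acid); 2 (S)-but-3-en-2-ol
Product: 3 bis[(2S)-but-3-en-2-yl] heptanedioate
Conditions: 2 (2.2 equiv), DCC (2.2 equiv), DMAP (0.2 equiv), CH2Cl2, 0 °C to rt
Reagents that add atoms: none
Why: Steglich esterification: the carbodiimide-activated acid is passed on by DMAP to the alcohol oxygen, so no carbinol C–O bond is broken and both (S) centres enter 3 unchanged.

Step 2
Reactants: 3 bis[(2S)-but-3-en-2-yl] heptanedioate
Product: 6 (2R,6R)-2,6-bis[(2E)-but-2-en-1-yl]heptanedioic acid, via bis[(E)-silyl ketene acetal] 4 (not isolated), via bis(trimethylsilyl) ester 5 (not isolated)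
Conditions: LiN(i-Pr)2 (2.6 equiv) and Me3SiCl (6 equiv) premixed in THF, −78 °C, slow addition of 3; then rt, then 55 °C; 1 M HCl
Reagents that add atoms: Me3SiCl, C[Si](C)(C)Cl (its Me3Si groups are carried only by 4 and 5 and leave on work-up; 6 keeps no reagent atoms other than hydrogen)
Why: Kinetic deprotonation of each ester by the amide in HMPA-free THF through a closed, cyclic transition state, with the chlorosilane on hand to trap each enolate as it forms, should give the bis[(E)-silyl ketene acetal] 4 (chain carbon cis to the allylic oxygen) before a mono-enolate can attack the far ester in a Dieckmann sense. On warming, each half undergoes a concerted suprafacial [3,3]-sigmatropic shift, which breaks the carbinol C–O bond, forms C4–C5 and C9–C10 and closes no ring; the closest known type is the Ireland–Claisen rearrangement of an ester of an enantiopure secondary allylic alcohol, run here at two sites insulated by three CH2 groups. C5 and C9 are each set by 1,3-chirality transfer: in the chair the carbinol methyl lies equatorial (this also fixes the E-crotyl alkene), so the (S)-carbinol presents one face of its vinyl terminus to one face of the (E)-ketene acetal, whose chain substituent is pseudo-axial, and this pairing gives R at each α-carbon. The step needs E-selective enolisation and a chair rather than a boat; the solvent and base secure the first, and the unconstrained acyclic substrate, in which the alternative chair must carry an axial methyl, secures the second. A single wrong-sense event gives the meso (2R,6S)-diacid, a diastereomer to be removed by crystallisation or chromatography (if need be at diol 7), so errors reduce the amount of 6 but hardly its enantiopurity, since the enantiomer requires two errors in one molecule.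

Step 3
Reactants: 6 (2R,6R)-2,6-bis[(2E)-but-2-en-1-yl]heptanedioic acid
Product: 7 (2R,6R)-2,6-bis[(2E)-but-2-en-1-yl]heptane-1,7-diol
Conditions: LiAlH4, THF, 0 °C to reflux; Fieser work-up
Reagents that add atoms: none
Why: LiAlH4 reduction of a carboxylic acid: the aluminium carboxylates are reduced to primary alcohols while the isolated alkenes are inert, and C5 and C9, next to non-enolisable carboxylate salts, keep their configuration.

Step 4
Reactants: 7 (2R,6R)-2,6-bis[(2E)-but-2-en-1-yl]heptane-1,7-diol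
Product: 8 bis(tert-butyldimethylsilyl) ether of 7
Conditions: TBSCl (2.4 equiv), imidazole, DMF, rt
Reagents that add atoms: tert-butyldimethylsilyl chloride, CC(C)(C)[Si](C)(C)Cl
Why: Imidazole-promoted silylation of two unhindered primary alcohols gives ethers that withstand the metathesis, borane, hydride and base of steps 5 to 12.

Step 5
Reactants: 8 bis(tert-butyldimethylsilyl) ether of 7
Product: 9 (4R,8R)-4,8-bis{[(tert-butyldimethylsilyl)oxy]methyl}undeca-1,10-diene
Conditions: ethylene (about 5 bar), second-generation Hoveyda–Grubbs catalyst RuCl2(H2IMes)(=CH-C6H4-2-O-i-Pr) (5 mol %), 1,4-benzoquinone (10 mol %), toluene, 40 °C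
Reagents that add atoms: ethylene, C=C
Why: Ethenolysis (cross-metathesis with ethylene): under excess ethylene each 1,2-disubstituted crotyl alkene trades its ethylidene end for a methylidene with loss of volatile propene, the same ethylene reverses closure to a nine-membered ring or oligomerisation, and the stereocentres are not touched.

Step 6
Reactants: 9 (4R,8R)-4,8-bis{[(tert-butyldimethylsilyl)oxy]methyl}undeca-1,10-diene
Product: 11 (4R,8R)-4,8-bis{[(tert-butyldimethylsilyl)oxy]methyl}undec-10-en-1-ol, via B-alkyl-9-BBN adduct 10 (not isolated)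
Conditions: 9-BBN-H (0.9 equiv), THF, 0 °C to rt; then NaOH, H2O2, 0 °C
Reagents that add atoms: 9-BBN-H, [H]B1C2CCCC1CCC2 (boron carried only by 10); hydrogen peroxide, OO (hydroxyl oxygen of 11)
Why: Anti-Markovnikov hydroboration–oxidation: the two allyl groups of C2-symmetric 9 are homotopic, so a slight deficit of borane can give only one mono-alcohol, formed in a statistical mixture from which unreacted 9 is recovered for recycling and the polar diol is removed.

Step 7
Reactants: 11 (4R,8R)-4,8-bis{[(tert-butyldimethylsilyl)oxy]methyl}undec-10-en-1-ol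
Product: 12 (4R,8R)-4,8-bis{[(tert-butyldimethylsilyl)oxy]methyl}undec-10-enal
Conditions: TEMPO (10 mol %), PhI(OAc)2 (1.1 equiv), CH2Cl2, rt
Reagents that add atoms: none
Why: Oxoammonium (TEMPO/PhI(OAc)2) oxidation stops at the aldehyde, spares the terminal alkene and the silyl ethers, and no stereocentre is α to the new carbonyl.

Step 8
Reactants: 12 (4R,8R)-4,8-bis{[(tert-butyldimethylsilyl)oxy]methyl}undec-10-enal; 13 ethyl 2-[bis(2,2,2-trifluoroethoxy)phosphoryl]propanoate
Product: 14 ethyl (2Z,6R,10R)-6,10-bis{[(tert-butyldimethylsilyl)oxy]methyl}-2-methyltrideca-2,12-dienoate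
Conditions: 13, KN(SiMe3)2, 18-crown-6, THF, −78 °C; then 12
Reagents that add atoms: 13, ethyl 2-[bis(2,2,2-trifluoroethoxy)phosphoryl]propanoate, CCOC(=O)C(C)P(=O)(OCC(F)(F)F)OCC(F)(F)F
Why: Still–Gennari olefination: with the electron-poor bis(trifluoroethyl) phosphonate and a dissociated potassium counter-ion the kinetic adduct eliminates faster than it reverts, which should place the C11 chain and CO2Et cis and so set the (Z)-C12=C13 geometry.

Step 9
Reactants: 14 ethyl (2Z,6R,10R)-6,10-bis{[(tert-butyldimethylsilyl)oxy]methyl}-2-methyltrideca-2,12-dienoate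
Product: 15 (2Z,6R,10R)-6,10-bis{[(tert-butyldimethylsilyl)oxy]methyl}-2-methyltrideca-2,12-dien-1-ol
Conditions: i-Bu2AlH (2.5 equiv), CH2Cl2, −78 to 0 °C; aq. potassium sodium tartrate
Reagents that add atoms: none
Why: 1,2-Reduction of an α,β-unsaturated ester by i-Bu2AlH gives the allylic alcohol with retention of the Z geometry and leaves the unactivated terminal alkene and the silyl ethers alone.

Step 10
Reactants: 15 (2Z,6R,10R)-6,10-bis{[(tert-butyldimethylsilyl)oxy]methyl}-2-methyltrideca-2,12-dien-1-ol
Product: 16 tert-butyldiphenylsilyl ether of 15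
Conditions: TBDPSCl, imidazole, CH2Cl2, 0 °C to rt
Reagents that add atoms: tert-butyldiphenylsilyl chloride, CC(C)(C)[Si](Cl)(c1ccccc1)c1ccccc1
Why: Silylation with the bulkier and far more acid-stable tert-butyldiphenylsilyl group marks C14–O as the one oxygen that is not exchanged for acetate later, since a free hydroxyl would be acetylated in step 14.

Step 11
Reactants: 16 tert-butyldiphenylsilyl ether of 15; 17 ethyl 4-hydroxybut-2-ynoate
Product: 19 3-[(2E,4R,8R,11Z)-4,8-bis{[(tert-butyldimethylsilyl)oxy]methyl}-13-[(tert-butyldiphenylsilyl)oxy]-12-methyltrideca-2,11-dien-1-yl]furan-2(5H)-one, via (Z)-hydroxy dienoate 18 (not isolated)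
Conditions: 17 (1.5 equiv), CpRu(MeCN)3PF6 (10 mol %), acetone, rt; then PPTS (cat.), CH2Cl2, rt, to finish the lactonisation
Reagents that add atoms: 17, ethyl 4-hydroxybut-2-ynoate, CCOC(=O)C#CCO
Why: Ruthenium-catalysed Alder-ene-type alkene–alkyne coupling: oxidative cyclisation of the monosubstituted alkene and the ynoate on the CpRu cation, β-hydride elimination from C4 and reductive elimination join C2 to the ynoate α-carbon with cis delivery of carbon and hydrogen, so CO2Et and CH2OH stand cis in 18 and lactonise to the butenolide, while the trisubstituted C12=C13 alkene is too hindered to take part.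

Step 12
Reactants: 19 butenolide 1,4-diene
Product: 20 3-[(4R,8R,11Z)-4,8-bis{[(tert-butyldimethylsilyl)oxy]methyl}-13-[(tert-butyldiphenylsilyl)oxy]-12-methyltridec-11-en-1-yl]furan-2(5H)-one
Conditions: TsNHNH2 and NaOAc in portions, DME–H2O, reflux
Reagents that add atoms: none
Why: Diimide reduction: the concerted syn transfer of H2 responds mainly to the degree of substitution, so the 1,2-disubstituted C3=C4 alkene should be saturated ahead of the two trisubstituted alkenes (butenolide C=C and C12=C13), as is usual for isolated alkenes beside α-alkyl butenolides, with the reagent fed in portions and the reaction stopped once 19 is consumed.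

Step 13
Reactants: 20 saturated bis-TBS TBDPS butenolide
Product: 21 3-[(4R,8R,11Z)-13-[(tert-butyldiphenylsilyl)oxy]-4,8-bis(hydroxymethyl)-12-methyltridec-11-en-1-yl]furan-2(5H)-one
Conditions: CSA (0.2 equiv), MeOH–CH2Cl2 (1:1), 0 °C
Reagents that add atoms: none
Why: Selective acid-catalysed desilylation: the two primary TBS ethers undergo methanolysis far faster than the tert-butyldiphenylsilyl ether, and the lactone and alkenes are inert to catalytic acid at 0 °C.

Step 14
Reactants: 21 diol
Product: 22 3-[(4R,8R,11Z)-4,8-bis(acetoxymethyl)-13-[(tert-butyldiphenylsilyl)oxy]-12-methyltridec-11-en-1-yl]furan-2(5H)-one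
Conditions: Ac2O, pyridine, DMAP (cat.), CH2Cl2, 0 °C to rt
Reagents that add atoms: acetic anhydride, CC(=O)OC(C)=O
Why: DMAP-catalysed acetylation of the two liberated primary alcohols is fast and mild enough for the butenolide, while C14–O stays blocked.

Step 15
Reactants: 22 diacetate TBDPS ether
Product: 23 3-[(4R,8R,11Z)-4,8-bis(acetoxymethyl)-13-hydroxy-12-methyltridec-11-en-1-yl]furan-2(5H)-one (CNP0139404.2)
Conditions: HF·pyridine, pyridine, THF, 0 °C to rt
Reagents that add atoms: none
Why: Fluoride-driven desilylation in a buffered acidic medium cleaves the Si–O bond without the basic species that could hydrolyse the acetates or deconjugate the butenolide, and so releases the Z-allylic alcohol of the target.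

## Compound list

1 | heptanedioic acid (pimelic acid) | OC(=O)CCCCCC(O)=O | starting material
2 | (S)-but-3-en-2-ol | C=C[C@H](C)O | starting material
3 | bis[(2S)-but-3-en-2-yl] heptanedioate | C=C[C@H](C)OC(=O)CCCCCC(=O)O[C@@H](C)C=C | intermediate
4 | (1E,6E)-1,7-bis[(2S)-but-3-en-2-yloxy]-1,7-bis(trimethylsilyloxy)hepta-1,6-diene | C=C[C@H](C)O/C(O[Si](C)(C)C)=C\CCC/C=C(/O[Si](C)(C)C)O[C@@H](C)C=C | intermediate
5 | bis(trimethylsilyl) (2R,6R)-2,6-bis[(2E)-but-2-en-1-yl]heptanedioate | C[Si](C)(C)OC(=O)[C@@H](C/C=C/C)CCC[C@H](C/C=C/C)C(=O)O[Si](C)(C)C | intermediate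
6 | (2R,6R)-2,6-bis[(2E)-but-2-en-1-yl]heptanedioic acid | OC(=O)[C@@H](C/C=C/C)CCC[C@H](C/C=C/C)C(O)=O | intermediate
7 | (2R,6R)-2,6-bis[(2E)-but-2-en-1-yl]heptane-1,7-diol | OC[C@@H](C/C=C/C)CCC[C@H](C/C=C/C)CO | intermediate
8 | bis(tert-butyldimethylsilyl) ether of 7 | CC(C)(C)[Si](C)(C)OC[C@@H](C/C=C/C)CCC[C@H](C/C=C/C)CO[Si](C)(C)C(C)(C)C | intermediate
9 | (4R,8R)-4,8-bis{[(tert-butyldimethylsilyl)oxy]methyl}undeca-1,10-diene | CC(C)(C)[Si](C)(C)OC[C@@H](CC=C)CCC[C@H](CC=C)CO[Si](C)(C)C(C)(C)C | intermediate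
10 | B-alkyl-9-BBN mono-adduct of 9 | CC(C)(C)[Si](C)(C)OC[C@@H](CC=C)CCC[C@H](CCCB1C2CCCC1CCC2)CO[Si](C)(C)C(C)(C)C | intermediate
11 | (4R,8R)-4,8-bis{[(tert-butyldimethylsilyl)oxy]methyl}undec-10-en-1-ol | CC(C)(C)[Si](C)(C)OC[C@@H](CC=C)CCC[C@H](CCCO)CO[Si](C)(C)C(C)(C)C | intermediate
12 | (4R,8R)-4,8-bis{[(tert-butyldimethylsilyl)oxy]methyl}undec-10-enal | CC(C)(C)[Si](C)(C)OC[C@@H](CC=C)CCC[C@H](CCC=O)CO[Si](C)(C)C(C)(C)C | intermediate
13 | ethyl 2-[bis(2,2,2-trifluoroethoxy)phosphoryl]propanoate | CCOC(=O)C(C)P(=O)(OCC(F)(F)F)OCC(F)(F)F | starting material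
14 | ethyl (2Z,6R,10R)-6,10-bis{[(tert-butyldimethylsilyl)oxy]methyl}-2-methyltrideca-2,12-dienoate | CC(C)(C)[Si](C)(C)OC[C@@H](CC=C)CCC[C@H](CC/C=C(/C)C(=O)OCC)CO[Si](C)(C)C(C)(C)C | intermediate
15 | (2Z,6R,10R)-6,10-bis{[(tert-butyldimethylsilyl)oxy]methyl}-2-methyltrideca-2,12-dien-1-ol | CC(C)(C)[Si](C)(C)OC[C@@H](CC=C)CCC[C@H](CC/C=C(/C)CO)CO[Si](C)(C)C(C)(C)C | intermediate
16 | tert-butyldiphenylsilyl ether of 15 | CC(C)(C)[Si](C)(C)OC[C@@H](CC=C)CCC[C@H](CC/C=C(/C)CO[Si](c1ccccc1)(c1ccccc1)C(C)(C)C)CO[Si](C)(C)C(C)(C)C | intermediate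
17 | ethyl 4-hydroxybut-2-ynoate | CCOC(=O)C#CCO | starting material
18 | ethyl (2Z)-4-hydroxy-2-[(2E)-alk-2-en-1-yl]but-2-enoate (open form of 19) | CC(C)(C)[Si](C)(C)OC[C@@H](/C=C/C/C(C(=O)OCC)=C/CO)CCC[C@H](CC/C=C(/C)CO[Si](c1ccccc1)(c1ccccc1)C(C)(C)C)CO[Si](C)(C)C(C)(C)C | intermediate
19 | 3-[(2E,4R,8R,11Z)-4,8-bis{[(tert-butyldimethylsilyl)oxy]methyl}-13-[(tert-butyldiphenylsilyl)oxy]-12-methyltrideca-2,11-dien-1-yl]furan-2(5H)-one | CC(C)(C)[Si](C)(C)OC[C@@H](/C=C/CC1=CCOC1=O)CCC[C@H](CC/C=C(/C)CO[Si](c1ccccc1)(c1ccccc1)C(C)(C)C)CO[Si](C)(C)C(C)(C)C | intermediate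
20 | 3-[(4R,8R,11Z)-4,8-bis{[(tert-butyldimethylsilyl)oxy]methyl}-13-[(tert-butyldiphenylsilyl)oxy]-12-methyltridec-11-en-1-yl]furan-2(5H)-one | CC(C)(C)[Si](C)(C)OC[C@@H](CCCC1=CCOC1=O)CCC[C@H](CC/C=C(/C)CO[Si](c1ccccc1)(c1ccccc1)C(C)(C)C)CO[Si](C)(C)C(C)(C)C | intermediate
21 | 3-[(4R,8R,11Z)-13-[(tert-butyldiphenylsilyl)oxy]-4,8-bis(hydroxymethyl)-12-methyltridec-11-en-1-yl]furan-2(5H)-one | OC[C@@H](CCCC1=CCOC1=O)CCC[C@H](CC/C=C(/C)CO[Si](c1ccccc1)(c1ccccc1)C(C)(C)C)CO | intermediate
22 | 3-[(4R,8R,11Z)-4,8-bis(acetoxymethyl)-13-[(tert-butyldiphenylsilyl)oxy]-12-methyltridec-11-en-1-yl]furan-2(5H)-one | CC(=O)OC[C@@H](CCCC1=CCOC1=O)CCC[C@H](CC/C=C(/C)CO[Si](c1ccccc1)(c1ccccc1)C(C)(C)C)COC(C)=O | intermediate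
23 | 3-[(4R,8R,11Z)-4,8-bis(acetoxymethyl)-13-hydroxy-12-methyltridec-11-en-1-yl]furan-2(5H)-one (CNP0139404.2) | CC(=O)OC[C@@H](CCCC1=CCOC1=O)CCC[C@H](CC/C=C(/C)CO)COC(C)=O | target

Total step count: 15
Longest linear sequence: 15 steps (1 to 23)

## Steps most likely to fail

**Step 2 (twofold Ireland–Claisen).**
- Incomplete E-selectivity in the enolisation, or leakage through boat transition states at either end, would divert material into the meso diastereomer.
- Removing that diastereomer may be laborious because the two centres are 1,5-related.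
- Ring-forming Claisen condensation could also compete with silylation.

The fallback sets out from 1 and comes back at 9, replacing steps 1 to 5. Acid 1 would be N-acylated onto two equivalents of (S)-4-benzyl-1,3-oxazolidin-2-one (DCC, DMAP, CH2Cl2) to give the bis-imide 1,7-bis[(4S)-4-benzyl-2-oxo-1,3-oxazolidin-3-yl]heptane-1,7-dione F1. Double enolisation with NaN(SiMe3)2 in THF at −78 °C and trapping with allyl iodide is a twofold Evans alkylation. Each chelated Z-enolate is attacked on the face away from its benzyl group, so this should give the (2R,6R)-diallyl bis-imide F2, whose diastereomers are chromatographically distinct. LiBH4 in Et2O–H2O would release the auxiliary and give (2R,6R)-2,6-di(prop-2-en-1-yl)heptane-1,7-diol F3, and silylation as in step 4 turns this into 9.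

**Step 12 (diimide reduction).**
- Chemoselectivity may erode through over-reduction of C12=C13 or of the butenolide alkene.
- The reduction of C3=C4 may be sluggish because of the branching at C5.

The fallback sets out from 16 and comes back at 20. It builds the arm in saturated form, so it leaves out steps 11 and 12.
- Chemoselective hydroboration of the monosubstituted alkene of 16 with 9-BBN-H would give the B-alkyl-9-BBN adduct F4.
- Oxidation (NaOH, H2O2) converts this into the primary alcohol F5.
- I2, PPh3 and imidazole (Appel-type iodination) convert it into the primary iodide F6.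
- The lithium enolate of the known 3-(phenylsulfanyl)oxolan-2-one (LiN(i-Pr)2, THF–DMPU, −78 °C to rt) would be alkylated by the iodide to the α-phenylsulfanyl lactone F7. It forms as epimers at the sulfur-bearing carbon, which is of no consequence.
- One equivalent of mCPBA at −78 °C oxidises sulfur ahead of the trisubstituted alkene to the sulfoxide F8.
- Thermal syn-elimination of the sulfoxide in toluene at reflux installs the endocyclic butenolide alkene, which gives 20.

**Step 5 (double ethenolysis).**
- The exchange may stall at an equilibrium mixture in which one or both crotyl arms persist.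
- The catalyst may be lost as its methylidene form.
- The alkene may migrate.

Any of these would leave mixtures that are hard to separate. The fallback sets out from 8 and comes back at 9. Ozonolysis of both crotyl alkenes (O3, CH2Cl2, −78 °C) would give the bis-ozonide F9. This is reduced in the same flask with PPh3 to the dialdehyde (3R,7R)-3,7-bis{[(tert-butyldimethylsilyl)oxy]methyl}nonanedial F10. Twofold Wittig methylenation (Ph3P=CH2 from MePPh3Br and KN(SiMe3)2, THF, −78 °C to rt) then gives 9. The stereocentres are β to the aldehydes and cannot be lost by enolisation.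

## Further compounds

F1 | step 2 | 1,7-bis[(4S)-4-benzyl-2-oxo-1,3-oxazolidin-3-yl]heptane-1,7-dione | O=C(CCCCCC(=O)N1[C@@H](Cc2ccccc2)COC1=O)N1[C@@H](Cc2ccccc2)COC1=O
F2 | step 2 | (2R,6R)-1,7-bis[(4S)-4-benzyl-2-oxo-1,3-oxazolidin-3-yl]-2,6-di(prop-2-en-1-yl)heptane-1,7-dione | O=C1OC[C@H](Cc2ccccc2)N1C(=O)[C@@H](CC=C)CCC[C@H](CC=C)C(=O)N1[C@@H](Cc2ccccc2)COC1=O
F3 | step 2 | (2R,6R)-2,6-di(prop-2-en-1-yl)heptane-1,7-diol | OC[C@@H](CC=C)CCC[C@H](CC=C)CO
F4 | step 12 | B-alkyl-9-BBN adduct of 16 | CC(C)(C)[Si](C)(C)OC[C@@H](CCCB1C2CCCC1CCC2)CCC[C@H](CC/C=C(/C)CO[Si](c1ccccc1)(c1ccccc1)C(C)(C)C)CO[Si](C)(C)C(C)(C)C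
F5 | step 12 | (4R,8R,11Z)-4,8-bis{[(tert-butyldimethylsilyl)oxy]methyl}-13-[(tert-butyldiphenylsilyl)oxy]-12-methyltridec-11-en-1-ol | CC(C)(C)[Si](C)(C)OC[C@@H](CCCO)CCC[C@H](CC/C=C(/C)CO[Si](c1ccccc1)(c1ccccc1)C(C)(C)C)CO[Si](C)(C)C(C)(C)C
F6 | step 12 | primary iodide from F5 | CC(C)(C)[Si](C)(C)OC[C@@H](CCCI)CCC[C@H](CC/C=C(/C)CO[Si](c1ccccc1)(c1ccccc1)C(C)(C)C)CO[Si](C)(C)C(C)(C)C
F7 | step 12 | 3-alkyl-3-(phenylsulfanyl)oxolan-2-one (epimers at C3 of the lactone) | CC(C)(C)[Si](C)(C)OC[C@@H](CCCC1(Sc2ccccc2)CCOC1=O)CCC[C@H](CC/C=C(/C)CO[Si](c1ccccc1)(c1ccccc1)C(C)(C)C)CO[Si](C)(C)C(C)(C)C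
F8 | step 12 | 3-alkyl-3-(phenylsulfinyl)oxolan-2-one (stereoisomers at C3 and sulfur) | CC(C)(C)[Si](C)(C)OC[C@@H](CCCC1(S(=O)c2ccccc2)CCOC1=O)CCC[C@H](CC/C=C(/C)CO[Si](c1ccccc1)(c1ccccc1)C(C)(C)C)CO[Si](C)(C)C(C)(C)C
F9 | step 5 | bis(1,2,4-trioxolane) (bis-ozonide) of 8 | CC(C)(C)[Si](C)(C)OC[C@@H](CC1OOC(C)O1)CCC[C@H](CC1OOC(C)O1)CO[Si](C)(C)C(C)(C)C
F10 | step 5 | (3R,7R)-3,7-bis{[(tert-butyldimethylsilyl)oxy]methyl}nonanedial | CC(C)(C)[Si](C)(C)OC[C@@H](CC=O)CCC[C@H](CC=O)CO[Si](C)(C)C(C)(C)C
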